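## Structural features

The target is an isoflavan: benzene ring A is fused to the dihydropyran ring C through C4a–C8a, with O1 on C8a and a free hydroxyl on C7, and C3 carries a second arene, ring B. Ring B is substituted at five of its six carbons in an alternating carbon–oxygen pattern: C1′ is bonded to C3, C2′ bears a hydroxyl, C3′ a prenyl group, and a 2,2-dimethyl-2H-pyran (ring D) is fused across C4′–C5′ with its oxygen on C4′. C3 is the only stereocentre (R); it is benzylic, lies between the methylenes C2 and C4, has no neighbouring stereocentre to relay from, and so must be set absolutely. The fragile groups are the prenyl olefin next to the 2′-phenol (acid closes it to a chroman), the styrene-type olefin of ring D (acid, electrophiles, hydrogenation) and the two electron-rich phenols; strong acid, hydrogenolysis and electrophilic halogen are therefore excluded once these groups are present. The real difficulty is twofold: a crowded, regiodefined ring B, and an enantiopure C3 in a ring that offers no handle for induction. The key step exploits ring A: O1 on C8a, the C4 methylene on C4a and the oxygen on C7 map onto an oxygen-bound alkyne (C8a≡C8), a propargylic alkyne (C4a≡C5) and a two-carbon alkyne whose boron becomes the C7 hydroxyl (C6–C7), so rings A and C can be closed together around a C3 that is already in place.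

## Logic of the disconnections

**28 back to 27.** The cut is the O2′–CH2 bond of an acetal protecting group. The last step must be neither acidic nor reductive, so a fluoride-labile SEM acetal is used. A silyl ether on O2′ was rejected: O2′ lies five atoms from the primary alkoxide needed later, which invites an oxygen-to-oxygen silyl shift, and aryl silyl ethers are also exposed to hydride and n-BuLi. The gain is one protecting group for the whole route; the demand is a hot fluoride step on a free phenol with the released formaldehyde trapped.

**27 back to 26 and 25.** C5–H is traced to C5–Si and C7–O to C7–B. Silicon is the steering group and boron the masked hydroxyl of the annulation, so both arrive with the ring-forming step. The demands are a boron oxidation that spares two olefins, and a C–Si cleavage by base: C5 is meta to both ring-A oxygens, so ipso-protonation by acid is unassisted and acid would destroy the prenyl group and ring D.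

**25 back to 23 and 24.** The bonds C4a–C8a, C5–C6 and C7–C8 are cut. This removes rings A and C at once and leaves one acyclic chain with a single stereocentre plus a two-carbon boron fragment; O1 is already bonded to C8a, so no aryl–oxygen bond has to be made. The forward step must favour cross- over homo-trimerisation, place boron meta to silicon, and run at room temperature, because an ynol ether with a β-hydrogen fragments on heating.

**23 back to 20 and 19.** The C8a≡C8 triple bond is traced to a dichlorovinyl ether, and the O1–C8a bond to a primary alcohol and trichloroethylene. This is the general way from an alcohol to a terminal alkynyl ether. The demand is that a potassium alkoxide be made in the presence of an alkynylsilane, so it must be formed cold and trapped at once.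

**19 back to 18, then 15 and 16.** The C3–C4 bond is cut and C2 is raised to the acyl level. The two arms at C3 are then unlike from the start: the carbonyl becomes C2–O and the electrophile becomes C4 with its alkyne. Enzymatic desymmetrisation of a symmetric 2-aryl-1,3-diol was weighed and set aside, because the monoester can racemise by acyl shift, the alkyne arm would need displacement of a primary sulfonate β to an electron-rich arene, and the sequence is longer. The gain is a stereocentre of predictable sense from one C–C bond formation; the demand is high facial selectivity without epimerisation of the α-aryl imide.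

**15 back to 12 and 13; 12 back to 11, then 8 and 9.** The N–acyl bond and the C1′–CH2 bond are cut, giving an aryl bromide and an acetate enolate equivalent. The coupling must insert into a hindered, electron-rich bromide without a Heck reaction at either olefin.

**8 back to 4 and 5.** Ring D is opened at its O–CMe2 bond and at the bond between the former aldehyde carbon and the olefinic carbon of the Grignard reagent. An aldehyde next to a phenol is a latent chromene, and its position fixes the regiochemistry of ring D. The demand is a dehydration under acid too weak to touch the prenyl group or the acetal.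

**4 back to 3, then 1 and 2.** The O4–acetal bond and the C3′–prenyl bond are cut. The carbon between the two oxygens is the most nucleophilic site of the resorcinol; bromine blocks the competing carbon and later serves as the coupling handle. The demands are C- over O-alkylation and discrimination between the two hydroxyls, which the hydrogen bond to the aldehyde provides.

## Other disconnections considered

**Alternative 1:** The cut runs through ring B itself (C1′–C2′, C2′–C3′, C4′–C5′). It leads to the enone diazoketone A2, in which the finished chroman sits on the β-carbon of an α,β-unsaturated diazomethyl ketone, and to the siloxyalkyne A3, which brings C3′, C4′ and the prenyl group. The ketone must carry one C=C, not a diene: a dienyl ketene would close on its own without an alkyne. Irradiation of A2 would trigger a Wolff rearrangement; regioselective ketene–alkyne [2+2], 4π opening, 6π closure and tautomerisation (a Danheiser benzannulation) would give A1 with 2′-OH free and O4′ silylated.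
- In its favour: the crowded 1′,2′,3′,4′ pattern would be assembled regiospecifically with the two ring-B oxygens already differentiated. This is better than the chosen plan, where that pattern rests on a modest C-prenylation. The step is metal-free and forms three bonds, equal to the chosen key step.
- Against it: A1 still lacks ring D, so desilylation, a chromene annulation at O4′/C5′ and pivalate removal must follow. C3 in A2 is the γ-position of an enone and would meet base during diazo transfer, so loss of configuration by dienolate formation is a real threat; C3 in 23 has no activating neighbour. A2 also needs its own asymmetric chroman synthesis.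
- Comparison: both are cascades through a strained unsaturated intermediate, but the benzannulation closes one ring and the cyclotrimerisation two. The alternative is expected to be no shorter.

**Alternative 2:** The cut is O1–C2, made on a precursor with one carbon too many at C3: the oxetane A5, whose two ring methylenes are enantiotopic. A chiral phosphoric acid such as TRIP would activate the oxetane, and the ring-A phenol would open one methylene, closing ring C and giving A4 with a quaternary C3 bearing a hydroxymethyl group. Oxidation to the formyl level and decarbonylation with RhCl(PPh3)3 (Tsuji–Wilkinson decarbonylation) would then replace that carbon by hydrogen with retention.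
- In its favour: configuration would be set by a catalyst and not a stoichiometric auxiliary, which is better than the chosen plan. Ring A would be bought with its oxygen in place, so neither boron nor silicon has to be removed, which is also better. The acid is weak enough for the prenyl group and ring D.
- Against it: A5 contains a 3-aryl-3-benzyl oxetane that needs its own multistep preparation, and the carbon deletion costs two to three further steps. The decarbonylation is the weak point: the rhodium alkyl at the benzylic tertiary C3 has β-hydrogens on C2 and C4 and could eliminate to an isoflavene, erasing the stereocentre, and hot rhodium hydrides could shift the prenyl double bond.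
- Comparison: one bond and one ring in the key step against three bonds and two rings. Configuration is set more elegantly but then put at risk, and the length is expected to be equal at best.

**Alternative 3:** The cuts are C4–C4a and O1–C8a, dividing the target into the aryl iodide A7 (ring A with its protected oxygen) and the chiral bromo alcohol A8 (ring B with C2, C3 and C4). With Pd(OAc)2 and norbornene (a Catellani-type sequence) the arylpalladium species would add to norbornene and palladate the ortho C–H. It would then take up the alkyl bromide of A8 at the tetravalent-palladium stage to form C4–C4a, extrude norbornene and end by ipso C–O bond formation with the tethered alcohol, giving A6.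
- In its favour: it is the most convergent of the four plans. Ring A needs no traceless groups, so only one deprotection would follow, which is better step economy after the key step than the chosen plan. A8 would come from the same kind of auxiliary alkylation that gives 19, so the source of chirality is equal.
- Against it: A7 has hydrogen at both ortho positions and the target needs C8 to stay unsubstituted. Without a second ortho substituent norbornene extrusion is slow, and a second C–H palladation and alkylation is to be expected. The closing aryl–oxygen reductive elimination with a primary alcohol must outrun β-hydride elimination, and under carbonate base A8 can lose HBr across its benzylic C–H or close to an oxetane.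
- Comparison: both plans build ring C in a metal-templated cascade. In the chosen plan the tether and the silyl group settle every regiochemical question; here the decisive ortho effect is missing from the substrate.

Key step: step 11

Abbreviations: SEM = 2-(trimethylsilyl)ethoxymethyl; prenyl = 3-methylbut-2-en-1-yl; Bpin = 4,4,5,5-tetramethyl-1,3,2-dioxaborolan-2-yl; ArB = 2,2-dimethyl-8-prenyl-7-(SEM-oxy)-2H-chromen-6-yl (the protected ring B/D unit).

Remark: the alkylation in step 7 is assumed to follow the usual chelated Z-enolate model, so that the (R)-configured auxiliary 13 gives R at C3; compounds 1, 2, 5, 9, 13, 16 and 24 are taken as purchasable.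

## Route

Step 1
Reactants: 1 5-bromo-2,4-dihydroxybenzaldehyde; 2 prenyl bromide
Product: 3 5-bromo-2,4-dihydroxy-3-prenylbenzaldehyde
Conditions: KOH (2.2 equiv), H2O, 0 °C → rt
Reagents that add atoms: none
Why: C-alkylation of a resorcinol dianion in water (phenoxide C-prenylation): hydrogen bonding to water damps the oxygens, and because bromine blocks C5 the only activated carbon is C3 between the two oxygens; O-prenyl ethers are the expected separable by-products.

Step 2
Reactants: 3 5-bromo-2,4-dihydroxy-3-prenylbenzaldehyde
Product: 4 5-bromo-2-hydroxy-3-prenyl-4-(SEM-oxy)benzaldehyde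
Conditions: SEMCl (1.05 equiv), i-Pr2NEt, CH2Cl2, 0 °C
Reagents that add atoms: 2-(trimethylsilyl)ethoxymethyl chloride (SEMCl), C[Si](C)(C)CCOCCl
Why: Williamson-type alkylation with a chloromethyl ether: the 2-hydroxyl is held in the hydrogen bond to the aldehyde and the 4-hydroxyl is the more acidic, so one equivalent of reagent should go to O4; the acetal cannot migrate to a neighbouring alkoxide later.

Step 3
Reactants: 4 5-bromo-2-hydroxy-3-prenyl-4-(SEM-oxy)benzaldehyde; 5 (2-methylprop-1-en-1-yl)magnesium bromide
Product: 8 6-bromo-2,2-dimethyl-8-prenyl-7-(SEM-oxy)-2H-chromene, via allylic carbinol 6 (not isolated), via ortho-quinone methide 7 (not isolated)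
Conditions: Me2C=CHMgBr (2.5 equiv), THF, 0 °C → rt; aq. NH4Cl; then PPTS (cat.), PhMe, 50 °C
Reagents that add atoms: none
Why: Grignard 1,2-addition gives carbinol 6, which under mild acid loses water to the ortho-quinone methide 7; oxa-6π electrocyclisation closes the 2,2-dimethyl-2H-pyran at the position dictated by the aldehyde. PPTS is too weak to protonate the prenyl olefin or cleave the acetal.

Step 4
Reactants: 8 6-bromo-2,2-dimethyl-8-prenyl-7-(SEM-oxy)-2H-chromene; 9 ethyl bromoacetate
Product: 11 ethyl 2-(ArB)acetate, via ethyl bromozincacetate 10 (not isolated)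
Conditions: Zn, THF, rt (forms 10); then 8, Pd(dba)2 (2 mol %), P(t-Bu)3 (2 mol %), THF, rt → 50 °C
Reagents that add atoms: none
Why: Palladium-catalysed α-arylation of a zinc ester enolate (Reformatsky reagent in a Negishi-type coupling): the bulky electron-rich phosphine promotes oxidative addition of zerovalent palladium into the ortho-substituted electron-rich bromide, and the neutral zinc enolate leaves the acetal and both olefins alone.

Step 5
Reactants: 11 ethyl 2-(ArB)acetate
Product: 12 2-(ArB)acetic acid
Conditions: LiOH, THF/MeOH/H2O, rt; then 1 M HCl to pH 4, 0 °C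
Reagents that add atoms: lithium hydroxide, [Li+].[OH-]
Why: Ester saponification; acidification only to pH 4 in the cold keeps the acetal and the prenyl group intact.

Step 6
Reactants: 12 2-(ArB)acetic acid; 13 (R)-4-benzyl-1,3-oxazolidin-2-one
Product: 15 (4R)-4-benzyl-3-[2-(ArB)acetyl]-1,3-oxazolidin-2-one, via mixed pivalic anhydride 14 (not isolated)
Conditions: t-BuCOCl, Et3N, THF, −20 °C; then 13, LiCl, −20 °C → rt
Reagents that add atoms: none
Why: N-acylation of the oxazolidinone through the mixed pivalic anhydride with Et3N/LiCl activation; the nucleophile attacks the less hindered arylacetyl carbonyl of 14.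

Step 7
Reactants: 15 (4R)-4-benzyl-3-[2-(ArB)acetyl]-1,3-oxazolidin-2-one; 16 3-bromo-1-(trimethylsilyl)prop-1-yne
Product: 18 (4R)-4-benzyl-3-[(2R)-2-(ArB)-5-(trimethylsilyl)pent-4-ynoyl]-1,3-oxazolidin-2-one, via sodium Z-enolate 17 (not isolated)
Conditions: NaN(SiMe3)2 (1.1 equiv), THF, −78 °C; then 16, −78 → −40 °C
Reagents that add atoms: none
Why: Evans auxiliary alkylation: NaN(SiMe3)2 gives the sodium-chelated Z-enolate 17, the benzyl group of the auxiliary shields one face and the propargylic bromide enters from the other, which with the (R)-auxiliary sets the future C3 as R. The silyl cap suppresses SN2′ attack, and allylic strain keeps the product from re-enolising.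

Step 8
Reactants: 18 (4R)-4-benzyl-3-[(2R)-2-(ArB)-5-(trimethylsilyl)pent-4-ynoyl]-1,3-oxazolidin-2-one
Product: 19 (2R)-2-(ArB)-5-(trimethylsilyl)pent-4-yn-1-ol
Conditions: LiBH4, H2O (1 equiv), Et2O, 0 °C
Reagents that add atoms: none
Why: Reductive cleavage of the N-acyl oxazolidinone with LiBH4 gives the primary alcohol and returns 13; no base able to epimerise the benzylic centre is present and the alkynylsilane is inert to borohydride.

Step 9
Reactants: 19 (2R)-2-(ArB)-5-(trimethylsilyl)pent-4-yn-1-ol
Product: 20 (E)-1,2-dichlorovinyl ether of 19
Conditions: KH (1.5 equiv), THF, −20 °C, short; then Cl2C=CHCl, −50 °C → rt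
Reagents that add atoms: trichloroethylene, ClC=C(Cl)Cl
Why: Alkoxide addition to dichloroacetylene formed in the flask from trichloroethylene (first half of the trichloroethylene route to alkynyl ethers); anti addition gives the E-dichlorovinyl ether. The alkoxide is made cold and trapped at once to limit its attack on the alkynylsilane, and the acetal on O2′ cannot shift to it.

Step 10
Reactants: 20 (E)-1,2-dichlorovinyl ether of 19
Product: 23 [(4R)-4-(ArB)-5-(ethynyloxy)pent-1-yn-1-yl]trimethylsilane, via chloroethynyl ether 21 (not isolated), via lithium alkynyl ether 22 (not isolated)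
Conditions: n-BuLi (2.3 equiv), THF, −78 → −40 °C; then MeOH, −78 °C; Et3N-washed silica, stored cold
Reagents that add atoms: none
Why: n-BuLi removes HCl to give chloroalkyne 21, and chlorine–lithium exchange gives the lithium alkynyl ether 22, which methanol protonates (second half of the trichloroethylene route). The C-silyl alkyne and the acetal tolerate n-BuLi at −78 °C; the product is kept cold and acid-free because terminal ynol ethers hydrate with acid and fragment on heating.

Step 11
Reactants: 23 [(4R)-4-(ArB)-5-(ethynyloxy)pent-1-yn-1-yl]trimethylsilane; 24 2-ethynyl-4,4,5,5-tetramethyl-1,3,2-dioxaborolane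
Product: 25 (3R)-3-(ArB)-5-(trimethylsilyl)-7-Bpin-chroman
Conditions: Cp*RuCl(cod) (10 mol %), 24 (3 equiv), ClCH2CH2Cl, rt, slow addition of 23, argon
Reagents that add atoms: none
Why: Proposed new method: Cp*RuCl, freed from cod, binds both alkynes of 23, and oxidative cyclisation gives a bicyclic ruthenacyclopentadiene; this forms C4a–C8a and closes ring C as a six-membered ring through the metallacycle. Insertion of 24 into the less hindered Ru–C8 bond and reductive elimination then form C7–C8 and C5–C6 and close ring A as a formal [4+2] onto the diene of the metallacycle. The closest known reaction type is the Cp*RuCl(cod)-catalysed [2+2+2] cyclotrimerisation of tethered diynes with alkynylboronates; 1-alkynyl ethers are known partners in rhodium-catalysed alkyne trimerisation, and what is new is the ynol ether oxygen inside the tether. No stereocentre is formed, and C3 is untouched because it has no activating neighbour. Two selectivities are needed: cross- over homo-trimerisation, secured by the tether, slow addition of 23 and excess 24; and the orientation of 24, secured by SiMe3 on C5, which sends the boron-bearing carbon to the unsubstituted C8 so that boron ends meta to silicon at C7. O1 arrives as the ynol ether oxygen, so no aryl–oxygen bond has to be made, and boron stands in for the C7 hydroxyl.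

Step 12
Reactants: 25 (3R)-3-(ArB)-5-(trimethylsilyl)-7-Bpin-chroman
Product: 26 (3R)-3-(ArB)-5-(trimethylsilyl)chroman-7-ol
Conditions: NaBO3·4H2O (4 equiv), THF/H2O, rt
Reagents that add atoms: sodium perborate, O[B-]1(O)OO[B-](O)(O)OO1.[Na+].[Na+]
Why: Oxidation of the arylboronate with perborate: hydroperoxide adds to boron, the aryl group shifts from boron to oxygen and hydrolysis gives the phenol; this nucleophilic oxidant should leave both olefins, the arylsilane and the acetal untouched.

Step 13
Reactants: 26 (3R)-3-(ArB)-5-(trimethylsilyl)chroman-7-ol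
Product: 27 (3R)-3-(ArB)chroman-7-ol
Conditions: KOSiMe3 (3 equiv), DMSO/H2O, 70 °C; aq. NH4Cl
Reagents that add atoms: none
Why: Base-mediated protodesilylation of an aryltrimethylsilane: silanolate or hydroxide adds to silicon and the silicate is protonated at the ipso carbon by water. Base is used because C5 is meta to both ring-A oxygens, so acid gets no help at the ipso carbon and would attack the prenyl group and ring D.

Step 14
Reactants: 27 (3R)-3-(ArB)chroman-7-ol
Product: 28 (3R)-3-[7-hydroxy-2,2-dimethyl-8-prenyl-2H-chromen-6-yl]chroman-7-ol (target)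
Conditions: Bu4NF (6 equiv), H2NCH2CH2NH2 (3 equiv), DMF, 80 °C; aq. NH4Cl
Reagents that add atoms: none
Why: Fluoride attacks the silicon of the acetal, ethene and formaldehyde are expelled and the 2′-phenoxide is freed; ethylenediamine traps formaldehyde before it can hydroxymethylate the electron-rich ring A, and the neutral work-up avoids acid-induced cyclisation of the prenyl group onto O2′.

## Compound list

1 | 5-bromo-2,4-dihydroxybenzaldehyde | O=Cc1cc(Br)c(O)cc1O | starting material
2 | prenyl bromide (1-bromo-3-methylbut-2-ene) | CC(C)=CCBr | starting material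
3 | 5-bromo-2,4-dihydroxy-3-prenylbenzaldehyde | O=Cc1cc(Br)c(O)c(CC=C(C)C)c1O | intermediate
4 | 5-bromo-2-hydroxy-3-prenyl-4-(SEM-oxy)benzaldehyde | O=Cc1cc(Br)c(OCOCC[Si](C)(C)C)c(CC=C(C)C)c1O | intermediate
5 | (2-methylprop-1-en-1-yl)magnesium bromide | CC(C)=C[Mg]Br | starting material
6 | 1-[5-bromo-2-hydroxy-3-prenyl-4-(SEM-oxy)phenyl]-3-methylbut-2-en-1-ol (racemic carbinol, not isolated) | CC(C)=CC(O)c1cc(Br)c(OCOCC[Si](C)(C)C)c(CC=C(C)C)c1O | intermediate
7 | 4-bromo-6-[(Z)-3-methylbut-2-enylidene]-2-prenyl-3-(SEM-oxy)cyclohexa-2,4-dien-1-one (ortho-quinone methide, not isolated) | CC(C)=C\C=C1/C(=O)C(CC=C(C)C)=C(OCOCC[Si](C)(C)C)C(Br)=C1 | intermediate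
8 | 6-bromo-2,2-dimethyl-8-prenyl-7-(SEM-oxy)-2H-chromene | Brc1cc2C=CC(C)(C)Oc2c(CC=C(C)C)c1OCOCC[Si](C)(C)C | intermediate
9 | ethyl bromoacetate | CCOC(=O)CBr | starting material
10 | ethyl bromozincacetate (Reformatsky reagent, not isolated) | CCOC(=O)C[Zn]Br | intermediate
11 | ethyl 2-(ArB)acetate | CCOC(=O)Cc1cc2C=CC(C)(C)Oc2c(CC=C(C)C)c1OCOCC[Si](C)(C)C | intermediate
12 | 2-(ArB)acetic acid | OC(=O)Cc1cc2C=CC(C)(C)Oc2c(CC=C(C)C)c1OCOCC[Si](C)(C)C | intermediate
13 | (R)-4-benzyl-1,3-oxazolidin-2-one | O=C1OC[C@@H](Cc2ccccc2)N1 | starting material
14 | 2-(ArB)acetic pivalic anhydride (not isolated) | CC(C)(C)C(=O)OC(=O)Cc1cc2C=CC(C)(C)Oc2c(CC=C(C)C)c1OCOCC[Si](C)(C)C | intermediate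
15 | (4R)-4-benzyl-3-[2-(ArB)acetyl]-1,3-oxazolidin-2-one | O=C1OC[C@@H](Cc2ccccc2)N1C(=O)Cc1cc2C=CC(C)(C)Oc2c(CC=C(C)C)c1OCOCC[Si](C)(C)C | intermediate
16 | 3-bromo-1-(trimethylsilyl)prop-1-yne | C[Si](C)(C)C#CCBr | starting material
17 | sodium Z-enolate of 15 (not isolated) | [Na+].[O-]/C(=C\c1cc2C=CC(C)(C)Oc2c(CC=C(C)C)c1OCOCC[Si](C)(C)C)N1[C@H](Cc2ccccc2)COC1=O | intermediate
18 | (4R)-4-benzyl-3-[(2R)-2-(ArB)-5-(trimethylsilyl)pent-4-ynoyl]-1,3-oxazolidin-2-one | O=C1OC[C@@H](Cc2ccccc2)N1C(=O)[C@H](CC#C[Si](C)(C)C)c1cc2C=CC(C)(C)Oc2c(CC=C(C)C)c1OCOCC[Si](C)(C)C | intermediate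
19 | (2R)-2-(ArB)-5-(trimethylsilyl)pent-4-yn-1-ol | OC[C@H](CC#C[Si](C)(C)C)c1cc2C=CC(C)(C)Oc2c(CC=C(C)C)c1OCOCC[Si](C)(C)C | intermediate
20 | [(4R)-4-(ArB)-5-{[(E)-1,2-dichloroethenyl]oxy}pent-1-yn-1-yl]trimethylsilane | Cl/C=C(/Cl)OC[C@H](CC#C[Si](C)(C)C)c1cc2C=CC(C)(C)Oc2c(CC=C(C)C)c1OCOCC[Si](C)(C)C | intermediate
21 | [(4R)-4-(ArB)-5-(chloroethynyloxy)pent-1-yn-1-yl]trimethylsilane (not isolated) | ClC#COC[C@H](CC#C[Si](C)(C)C)c1cc2C=CC(C)(C)Oc2c(CC=C(C)C)c1OCOCC[Si](C)(C)C | intermediate
22 | lithium acetylide of 23 (lithium alkynyl ether, not isolated) | [Li]C#COC[C@H](CC#C[Si](C)(C)C)c1cc2C=CC(C)(C)Oc2c(CC=C(C)C)c1OCOCC[Si](C)(C)C | intermediate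
23 | [(4R)-4-(ArB)-5-(ethynyloxy)pent-1-yn-1-yl]trimethylsilane (key-step precursor) | C#COC[C@H](CC#C[Si](C)(C)C)c1cc2C=CC(C)(C)Oc2c(CC=C(C)C)c1OCOCC[Si](C)(C)C | intermediate
24 | 2-ethynyl-4,4,5,5-tetramethyl-1,3,2-dioxaborolane | C#CB1OC(C)(C)C(C)(C)O1 | starting material
25 | (3R)-3-(ArB)-5-(trimethylsilyl)-7-Bpin-chroman (key-step product) | C[Si](C)(C)c1cc(B2OC(C)(C)C(C)(C)O2)cc2OC[C@H](Cc12)c1cc2C=CC(C)(C)Oc2c(CC=C(C)C)c1OCOCC[Si](C)(C)C | intermediate
26 | (3R)-3-(ArB)-5-(trimethylsilyl)chroman-7-ol | C[Si](C)(C)c1cc(O)cc2OC[C@H](Cc12)c1cc2C=CC(C)(C)Oc2c(CC=C(C)C)c1OCOCC[Si](C)(C)C | intermediate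
27 | (3R)-3-(ArB)chroman-7-ol | Oc1ccc2c(c1)OC[C@H](C2)c1cc2C=CC(C)(C)Oc2c(CC=C(C)C)c1OCOCC[Si](C)(C)C | intermediate
28 | (3R)-3-[7-hydroxy-2,2-dimethyl-8-prenyl-2H-chromen-6-yl]chroman-7-ol | CC(C)=CCc1c(O)c([C@@H]2COc3cc(O)ccc3C2)cc2c1OC(C)(C)C=C2 | target

## Step count and least certain steps

Total step count: 14. Longest linear sequence: 14 steps, from 1 to 28; all other components are purchased.

**Step 11 (key step).** The ynol ether may be diverted before it cyclises, by hydration from traces of water, by formation of a ruthenium alkoxyvinylidene or by thermal fragmentation. Oxidative cyclisation of a 1,7-diyne with a silylated terminus may also be slow enough for 24 to trimerise with itself, and orientation control may be incomplete. The fallback uses known chemistry, sets out from 15 and returns at 27. 2,4-Dihydroxybenzaldehyde would be silylated (t-BuMe2SiCl, imidazole) to 2,4-bis(tert-butyldimethylsilyloxy)benzaldehyde F1, reduced with NaBH4 to the benzylic alcohol F2 and brominated (PPh3, CBr4) to the benzyl bromide F3. Enolate 17, made from 15 as in step 7, would be alkylated with F3 to the imide F4; facial control is the same, so the sense at C3 is the same. LiBH4 would give the alcohol F5. Bu4NF at room temperature would free both ring-A phenols in the triol F6 without touching the SEM acetal. A Mitsunobu etherification (PPh3, diisopropyl azodicarboxylate, high dilution) would close O1–C2 to give 27, which enters step 14.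

**Step 9.** The potassium alkoxide may attack the alkynylsilane, transferring silicon from carbon to oxygen, before it is trapped by dichloroacetylene. The fallback sets out from 19 and returns at 23 without ever forming an alkoxide. Formylation with acetic formic anhydride and pyridine would give the formate F7. Wittig-type dichloromethylenation (PPh3, CCl4, THF, 60 °C) would give the 2,2-dichlorovinyl ether F8. n-BuLi would then take F8 through 21 and 22 to 23.

**Step 13.** C–Si cleavage may be slow because the ring carries a phenoxide under the basic conditions, and prolonged heating in base may start to move the prenyl double bond into conjugation. The fallback sets out from 23 and returns at 27 without an aryl–silicon bond. K2CO3 in MeOH would remove the alkynyl silyl group to give the bis-terminal diyne F9. Cyclotrimerisation with 24 under the conditions of step 11 would give the silicon-free 7-boronate F10 together with its C6-boryl regioisomer F11, since orientation control is given up; these would have to be separated. Perborate oxidation of F10 would give 27.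

**Step 1.** O-alkylation and double alkylation may outweigh C-alkylation, since bromine lowers the nucleophilicity of the ring. The fallback sets out from 1 and returns at 3. A Tsuji–Trost O-alkylation with tert-butyl 2-methylbut-3-en-2-yl carbonate and Pd(PPh3)4 would give the 4-O-(1,1-dimethylallyl) ether F12. Heating in PhMe would then deliver the prenyl group to C3 by aromatic Claisen rearrangement, C5 being blocked.

**Step 4.** Oxidative addition into the hindered, electron-rich bromide may be slow, leaving the zinc enolate to condense with itself. The fallback sets out from 8 and returns at 12. Palladium-catalysed malonate arylation (dimethyl malonate, Pd(dba)2, P(t-Bu)3, K3PO4, PhMe, 70 °C) would give the dimethyl arylmalonate F13. Saponification would give the arylmalonic acid F14, which would lose CO2 on gentle warming at pH 4 to give 12.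

## Further compounds

F1 | step 11 | 2,4-bis(tert-butyldimethylsilyloxy)benzaldehyde | O=Cc1ccc(O[Si](C)(C)C(C)(C)C)cc1O[Si](C)(C)C(C)(C)C
F2 | step 11 | [2,4-bis(tert-butyldimethylsilyloxy)phenyl]methanol | OCc1ccc(O[Si](C)(C)C(C)(C)C)cc1O[Si](C)(C)C(C)(C)C
F3 | step 11 | 2,4-bis(tert-butyldimethylsilyloxy)benzyl bromide | BrCc1ccc(O[Si](C)(C)C(C)(C)C)cc1O[Si](C)(C)C(C)(C)C
F4 | step 11 | (4R)-4-benzyl-3-{(2R)-2-(ArB)-3-[2,4-bis(tert-butyldimethylsilyloxy)phenyl]propanoyl}-1,3-oxazolidin-2-one | O=C1OC[C@@H](Cc2ccccc2)N1C(=O)[C@H](Cc1ccc(O[Si](C)(C)C(C)(C)C)cc1O[Si](C)(C)C(C)(C)C)c1cc2C=CC(C)(C)Oc2c(CC=C(C)C)c1OCOCC[Si](C)(C)C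
F5 | step 11 | (2R)-2-(ArB)-3-[2,4-bis(tert-butyldimethylsilyloxy)phenyl]propan-1-ol | OC[C@H](Cc1ccc(O[Si](C)(C)C(C)(C)C)cc1O[Si](C)(C)C(C)(C)C)c1cc2C=CC(C)(C)Oc2c(CC=C(C)C)c1OCOCC[Si](C)(C)C
F6 | step 11 | 4-[(2R)-2-(ArB)-3-hydroxypropyl]benzene-1,3-diol | OC[C@H](Cc1ccc(O)cc1O)c1cc2C=CC(C)(C)Oc2c(CC=C(C)C)c1OCOCC[Si](C)(C)C
F7 | step 9 | (2R)-2-(ArB)-5-(trimethylsilyl)pent-4-yn-1-yl formate | O=COC[C@H](CC#C[Si](C)(C)C)c1cc2C=CC(C)(C)Oc2c(CC=C(C)C)c1OCOCC[Si](C)(C)C
F8 | step 9 | [(4R)-4-(ArB)-5-[(2,2-dichloroethenyl)oxy]pent-1-yn-1-yl]trimethylsilane | ClC(Cl)=COC[C@H](CC#C[Si](C)(C)C)c1cc2C=CC(C)(C)Oc2c(CC=C(C)C)c1OCOCC[Si](C)(C)C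
F9 | step 13 | 6-[(2R)-1-(ethynyloxy)pent-4-yn-2-yl]-2,2-dimethyl-8-prenyl-7-(SEM-oxy)-2H-chromene | C#COC[C@H](CC#C)c1cc2C=CC(C)(C)Oc2c(CC=C(C)C)c1OCOCC[Si](C)(C)C
F10 | step 13 | (3R)-3-(ArB)-7-Bpin-chroman | CC1(C)OB(OC1(C)C)c1ccc2c(c1)OC[C@H](C2)c1cc2C=CC(C)(C)Oc2c(CC=C(C)C)c1OCOCC[Si](C)(C)C
F11 | step 13 | (3R)-3-(ArB)-6-Bpin-chroman (regioisomeric by-product) | CC1(C)OB(OC1(C)C)c1ccc2OC[C@H](Cc2c1)c1cc2C=CC(C)(C)Oc2c(CC=C(C)C)c1OCOCC[Si](C)(C)C
F12 | step 1 | 5-bromo-2-hydroxy-4-[(2-methylbut-3-en-2-yl)oxy]benzaldehyde | O=Cc1cc(Br)c(OC(C)(C)C=C)cc1O
F13 | step 4 | dimethyl 2-(ArB)malonate | COC(=O)C(C(=O)OC)c1cc2C=CC(C)(C)Oc2c(CC=C(C)C)c1OCOCC[Si](C)(C)C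
F14 | step 4 | 2-(ArB)malonic acid | OC(=O)C(C(=O)O)c1cc2C=CC(C)(C)Oc2c(CC=C(C)C)c1OCOCC[Si](C)(C)C
A1 | alternative 1 | (R)-isoflavan with 2′-OH, 3′-prenyl, 4′-O-triisopropylsilyl and 7-O-pivaloyl, ring D absent | CC(C)=CCc1c(O)c([C@@H]2COc3cc(OC(=O)C(C)(C)C)ccc3C2)ccc1O[Si](C(C)C)(C(C)C)C(C)C
A2 | alternative 1 | (E)-1-diazo-4-[(3R)-7-(pivaloyloxy)chroman-3-yl]but-3-en-2-one | [N-]=[N+]=CC(=O)/C=C/[C@@H]1COc2cc(OC(=O)C(C)(C)C)ccc2C1
A3 | alternative 1 | triisopropyl[(5-methylhex-4-en-1-yn-1-yl)oxy]silane | CC(C)=CCC#CO[Si](C(C)C)(C(C)C)C(C)C
A4 | alternative 2 | 3-hydroxymethyl isoflavan bis(tert-butyldimethylsilyl) ether, C3 configured to give the target on stereoretentive loss of the hydroxymethyl carbon | CC(C)=CCc1c(O[Si](C)(C)C(C)(C)C)c([C@]2(CO)COc3cc(O[Si](C)(C)C(C)(C)C)ccc3C2)cc2c1OC(C)(C)C=C2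
A5 | alternative 2 | 3-aryl-3-[2-hydroxy-4-(tert-butyldimethylsilyloxy)benzyl]oxetane (aryl = silylated ring B/D unit) | CC(C)=CCc1c(O[Si](C)(C)C(C)(C)C)c(C2(Cc3ccc(O[Si](C)(C)C(C)(C)C)cc3O)COC2)cc2c1OC(C)(C)C=C2
A6 | alternative 3 | (R)-isoflavan bis-SEM ether | CC(C)=CCc1c(OCOCC[Si](C)(C)C)c([C@@H]2COc3cc(OCOCC[Si](C)(C)C)ccc3C2)cc2c1OC(C)(C)C=C2
A7 | alternative 3 | 1-iodo-3-(SEM-oxy)benzene | Ic1cccc(OCOCC[Si](C)(C)C)c1
A8 | alternative 3 | (2R)-3-bromo-2-(ArB)propan-1-ol | OC[C@H](CBr)c1cc2C=CC(C)(C)Oc2c(CC=C(C)C)c1OCOCC[Si](C)(C)C
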